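I was to read both flasks at 40 s, so I asked which clocks in them would have run down well before that reading.

- winter: starting material 20 mM; coupling partner 0.700 equiv; time 40 s
- summer: starting material 20 mM; coupling partner 1.40 equiv; time 40 s

    starting material ⇌ tight pair (K1 = 9.8 × 10⁻⁴, k1 = 0.023 s⁻¹)
    tight pair ⇌ loose pair (K2 = 0.39, k2 = 220 s⁻¹)
    coupling partner + tight pair ⇌ target (K3 = 100 M⁻¹, k3 = 3.4 × 10⁵ M⁻¹ s⁻¹)
    coupling partner + loose pair → isomer of the product (k4 = 2.6 × 10⁵ M⁻¹ s⁻¹)
    2 coupling partner → self-condensation product (k5 = 4.9 M⁻¹ s⁻¹)

1. which of these there is most of at the end, counted by the starting material in it, winter (loose pair / isomer of the product / tight pair / starting material)
2. which of these there is most of at the end, counted by the starting material in it, summer (loose pair / isomer of the product / tight pair / starting material)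
3. how much there is at the end of the one of these that leads, in percent of the starting material charged: winter
4. how much there is at the end of the one of these that leads, in percent of the starting material charged: summer

- a doubled species enters its step squared and goes two at a time
- run time (winter): 40 s

I counted in fractions of the starting-material charge. On the first rung I took, a loose pair met winter's starting coupling partner at 3640 s⁻¹, faster than its return at 564 s⁻¹. One rung down, a tight pair moved on at 220 s⁻¹, faster than its return to starting material at 23.5 s⁻¹. Below those, the exchange of starting material and tight pair relaxed in 0.0295 s in winter, far shorter than the reading time. So, with coupling partner high, I took both pairs as traces and the forward step 1 as the rate-limiting step, feeding the isomer of the product at 0.023 s⁻¹ on the starting material present, with a half-life of 30 s by that forward step alone. Self-condensation ran on a shorter clock, with a first half-life of 7.29 s in winter and 3.64 s in summer.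

That comparison gave me the quantity to carry, the balance fraction: the level of free coupling partner, as a fraction of the starting-material charge, at which self-condensation uses it as fast as the full charge feeds the isomer. It came to 0.343. Winter was charged at 2.04 times this level and summer at 4.09 times. I solved the two ends and joined them there. Above the balance fraction, I let self-condensation set the fall, which took 7.61 s in winter and 11.2 s in summer. Below it, I let the remaining coupling partner go to the isomer. With the feed held at full charge, that gave isomer ceilings of 51.8 % and 60.1 %, too loose to name a leader. The reckoning did put the gain from doubling the charge near 8.4 percentage points.

The forecast named starting material at 64 % for winter and starting material at 58 % for summer, holding that “doubling the charge helps only slightly because self-condensation is second order”.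

The simulation gave starting material at 64.7 % in winter and starting material at 59.1 % in summer.

The difference in equivalents of coupling partner may be called the main reason for the gap between the flasks: summer's starting material stood at 59.1 %, and without that difference it stood at 64.7 %, higher by 5.6 points. At 20.0 s, winter's free coupling partner was 0.0319 of the charge, below the balance fraction of 0.343, and the isomer of the product then rose 3.2 points. The neighbour charged at 5.0 mM has a balance fraction of 0.685, close to its charge of 0.700 equiv, and it gave more isomer of the product, 47.8 % against winter's 35.2 %.

(Its constants were set for the occasion, and the outcome is calculated.)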